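**Retrosynthetic overview**

1. The target is cut at the Ar–CH2–Ar bond (Friedel–Crafts benzylation, then fourfold O-demethylation) into two copies of one monomer, (S)-herbertenediol dimethyl ether 14; one copy is first oxidised at its aryl methyl group to the benzylic alcohol 16.
2. 14 comes from cyclopentanone 11 by cleaving a spectator vinyl group to CHO and reducing both carbonyls in one Wolff–Kishner step: the ring C=O becomes the ring CH2 next to CMe2, and the CHO becomes the benzylic-carbon methyl.
3. Key disconnection: in each cyclopentane, the bond between the CH2 next to CMe2 and the middle CH2. It is formed as the C(=O)–CH2 bond of 11 by enantioselective, desymmetrising Rh-hydroacylation of the achiral aldehyde 10.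
4. Enabling feature: the ring's three-CH2 chain lies between two contiguous quaternary carbons. The CH2 next to CMe2 can therefore be an aldehyde carbon and the other two CH2 a vinyl group on the benzylic carbon (a 4-pentenal); the benzylic CH3 is carried as a second, enantiotopic vinyl group, so this carbon is prochiral until the ring closes.
5. 10 comes from a Claisen rearrangement (creates the aryl-C–CMe2 bond and both quaternary carbons; E/Z isomers converge) of dienyl isobutenyl ether 9, made from 3,4-dimethoxytoluene via ester 4, divinyl carbinol 6 and dienol 7. The arene rings are bought; each cyclopentane is closed once, in step 5.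

Key step: step 5

Assumption: the sense in which Rh/(S)-BINAP chooses between the two enantiotopic vinyl groups of 10 cannot be derived with certainty; (S)-BINAP is written for the (S)-ketone 11, and the (R)-ligand is to be used instead if a first run shows the opposite sense.

**Route**

Step 1
Reactants: 1 1,2-dimethoxy-4-methylbenzene (3,4-dimethoxytoluene); 2 methyl chloroformate
Product: 4 methyl 2,3-dimethoxy-5-methylbenzoate, via aryllithium 3 (not isolated)
Conditions: n-BuLi, TMEDA, Et2O, 0 °C → rt; then added to ClCO2Me, THF, −78 °C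
Reagents that add atoms: methyl chloroformate, COC(=O)Cl
Why: Directed ortho-metalation places lithium ortho to a methoxy group at the position not flanked by the methyl group, and acylation of the aryllithium by the chloroformate (inverse addition) should give the ester.

Step 2
Reactants: 4 methyl 2,3-dimethoxy-5-methylbenzoate; 5 vinylmagnesium bromide
Product: 6 3-(2,3-dimethoxy-5-methylphenyl)penta-1,4-dien-3-ol
Conditions: CH2=CHMgBr (2.5 equiv), THF, −78 → 0 °C; then pH 7 buffer
Reagents that add atoms: vinylmagnesium bromide, C=C[Mg]Br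
Why: Double 1,2-addition of the Grignard reagent to the ester through the transient aryl vinyl ketone should give the symmetric tertiary bis-allylic alcohol.

Step 3
Reactants: 6 3-(2,3-dimethoxy-5-methylphenyl)penta-1,4-dien-3-ol
Product: 7 3-(2,3-dimethoxy-5-methylphenyl)penta-2,4-dien-1-ol (2E/2Z mixture)
Conditions: Ph3SiOReO3 (2 mol%), Et2O, 0 °C
Reagents that add atoms: none
Why: Oxo-rhenium-catalysed 1,3-transposition of the allylic alcohol ([3,3] shift of the perrhenate ester) is driven to the primary alcohol by conjugation of the new diene with the arene; the E/Z ratio does not matter because both isomers converge in step 4.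

Step 4
Reactants: 7 3-(2,3-dimethoxy-5-methylphenyl)penta-2,4-dien-1-ol; 8 1-iodo-2-methylprop-1-ene
Product: 10 3-(2,3-dimethoxy-5-methylphenyl)-3-ethenyl-2,2-dimethylpent-4-enal, via dienyl isobutenyl ether 9 (not isolated)
Conditions: CuI (10 mol%), 3,4,7,8-tetramethyl-1,10-phenanthroline (20 mol%), Cs2CO3 (1.5 equiv), o-xylene, 120 °C
Reagents that add atoms: 1-iodo-2-methylprop-1-ene, CC(C)=CI
Why: Cu-catalysed C–O coupling of the allylic alcohol with the vinyl iodide gives the allyl vinyl ether, which at the same temperature should undergo chair Claisen rearrangement to the aldehyde with two contiguous quaternary carbons; both alkene isomers of 7 give the same achiral 10 because the new quaternary carbon carries two identical vinyl groups.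

Step 5
Reactants: 10 3-(2,3-dimethoxy-5-methylphenyl)-3-ethenyl-2,2-dimethylpent-4-enal
Product: 11 (3S)-3-(2,3-dimethoxy-5-methylphenyl)-3-ethenyl-2,2-dimethylcyclopentan-1-one
Conditions: [Rh(nbd)((S)-BINAP)]BF4 (5 mol%, activated with H2, then Ar), CH2Cl2, 25 → 40 °C
Reagents that add atoms: none
Why: Cationic Rh(I) adds oxidatively into the aldehyde C–H bond, one vinyl group inserts into Rh–H with hydride going to the internal carbon to give a six-membered acyl-rhodacycle, and C–C reductive elimination joins the acyl carbon to the terminal vinyl carbon. The closest known reaction type is the Rh(I)/chiral bisphosphine intramolecular hydroacylation of 4-pentenals, including desymmetrisation of 4-pentenals that carry two identical alkenyl groups on C3. The cyclopentanone closes in a formally 5-endo-trig mode that runs through the six-membered metallacycle. The benzylic quaternary carbon becomes a stereocentre only through the choice between its two enantiotopic vinyl groups, and this choice is controlled by the BINAP ligand, because aryl and spectator vinyl occupy different pseudo-axial and pseudo-equatorial sites of the metallacycle inside the chiral pocket. The step needs group selectivity between the vinyl groups and cyclisation faster than decarbonylation. The two flanking quaternary carbons secure this: there are no α- or allylic hydrogens, so enolisation and alkene isomerisation are excluded, and Thorpe–Ingold compression speeds up ring closure.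

Step 6
Reactants: 11 (3S)-3-(2,3-dimethoxy-5-methylphenyl)-3-ethenyl-2,2-dimethylcyclopentan-1-one
Product: 12 (1S)-1-(2,3-dimethoxy-5-methylphenyl)-2,2-dimethyl-3-oxocyclopentane-1-carbaldehyde
Conditions: OsO4 (2 mol%), NaIO4 (4 equiv), 2,6-lutidine, dioxane–H2O (3:1), rt
Reagents that add atoms: sodium periodate, [Na+].[O-]I(=O)(=O)=O (oxygen source, delivered through catalytic osmium tetroxide, O=[Os](=O)(=O)=O)
Why: Lemieux–Johnson oxidation (catalytic dihydroxylation, then periodate glycol cleavage) should remove the terminal CH2 of the spectator vinyl group while sparing the electron-rich arene that ozone could attack.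

Step 7
Reactants: 12 (1S)-1-(2,3-dimethoxy-5-methylphenyl)-2,2-dimethyl-3-oxocyclopentane-1-carbaldehyde
Product: 14 1,2-dimethoxy-5-methyl-3-[(1S)-1,2,2-trimethylcyclopentyl]benzene, via bis-hydrazone 13 (not isolated)
Conditions: N2H4·H2O, diethylene glycol, 130 °C; then KOH, distil to 200 °C (Huang-Minlon)
Reagents that add atoms: none
Why: Wolff–Kishner reduction should turn the aldehyde into the methyl group on the benzylic carbon and the hindered ring ketone into CH2 in one operation, and the quaternary stereocentre cannot epimerise.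

Step 8
Reactants: 14 1,2-dimethoxy-5-methyl-3-[(1S)-1,2,2-trimethylcyclopentyl]benzene
Product: 15 3,4-dimethoxy-5-[(1S)-1,2,2-trimethylcyclopentyl]benzaldehyde
Conditions: (NH4)2Ce(NO3)6 (4.2 equiv), MeCN–H2O (4:1), 0 °C → rt
Reagents that add atoms: water, O
Why: Single-electron oxidation of the electron-rich arene by Ce(IV) and loss of a benzylic proton should oxidise the only benzylic C–H position, the methyl group para to a methoxy group, to the aldehyde (side-chain oxidation of a p-methoxytoluene), after which the formyl group deactivates the ring.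

Step 9
Reactants: 15 3,4-dimethoxy-5-[(1S)-1,2,2-trimethylcyclopentyl]benzaldehyde
Product: 16 {3,4-dimethoxy-5-[(1S)-1,2,2-trimethylcyclopentyl]phenyl}methanol
Conditions: NaBH4, MeOH, 0 °C
Reagents that add atoms: none
Why: Borohydride reduction of the aryl aldehyde should give the benzylic alcohol.

Step 10
Reactants: 16 {3,4-dimethoxy-5-[(1S)-1,2,2-trimethylcyclopentyl]phenyl}methanol; 14 1,2-dimethoxy-5-methyl-3-[(1S)-1,2,2-trimethylcyclopentyl]benzene
Product: 17 3-({3,4-dimethoxy-5-[(1S)-1,2,2-trimethylcyclopentyl]phenyl}methyl)-1,2-dimethoxy-4-methyl-6-[(1S)-1,2,2-trimethylcyclopentyl]benzene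
Conditions: TfOH (5 mol%), (CF3)2CHOH–CH2Cl2, 0 °C; 16 added slowly to 14 (3 equiv, excess recovered)
Reagents that add atoms: none
Why: In this dehydrative Friedel–Crafts benzylation the p-methoxy-stabilised benzylic cation from 16 should attack 14 at C6, between the C1 methoxy group and the methyl group, the only accessible activated position (the other free position, C4, para to that methoxy group, is shielded by the quaternary cyclopentyl group and the methyl group), while excess 14 and slow addition suppress self-alkylation of 16.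

Step 11
Reactants: 17 3-({3,4-dimethoxy-5-[(1S)-1,2,2-trimethylcyclopentyl]phenyl}methyl)-1,2-dimethoxy-4-methyl-6-[(1S)-1,2,2-trimethylcyclopentyl]benzene
Product: 18 3-({3,4-dihydroxy-5-[(1S)-1,2,2-trimethylcyclopentyl]phenyl}methyl)-4-methyl-6-[(1S)-1,2,2-trimethylcyclopentyl]benzene-1,2-diol (CNP0137546.1)
Conditions: BBr3 (6 equiv), CH2Cl2, −78 → 0 °C; then H2O, under Ar
Reagents that add atoms: none
Why: BBr3 should cleave the four aryl methyl ethers through aryloxyboron intermediates (Lewis-acid ether cleavage) without touching the diarylmethane or the quaternary centres.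

**Compound list**

1 | 1,2-dimethoxy-4-methylbenzene (3,4-dimethoxytoluene) | COc1ccc(C)cc1OC | starting material
2 | methyl chloroformate | COC(=O)Cl | starting material
3 | (2,3-dimethoxy-5-methylphenyl)lithium | [Li]c1cc(C)cc(OC)c1OC | intermediate
4 | methyl 2,3-dimethoxy-5-methylbenzoate | COC(=O)c1cc(C)cc(OC)c1OC | intermediate
5 | vinylmagnesium bromide | C=C[Mg]Br | starting material
6 | 3-(2,3-dimethoxy-5-methylphenyl)penta-1,4-dien-3-ol | C=CC(O)(C=C)c1cc(C)cc(OC)c1OC | intermediate
7 | 3-(2,3-dimethoxy-5-methylphenyl)penta-2,4-dien-1-ol (2E/2Z mixture, alkene geometry left open) | C=CC(=CCO)c1cc(C)cc(OC)c1OC | intermediate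
8 | 1-iodo-2-methylprop-1-ene | CC(C)=CI | starting material
9 | 1-{5-[(2-methylprop-1-en-1-yl)oxy]penta-1,3-dien-3-yl}-2,3-dimethoxy-5-methylbenzene (E/Z mixture) | C=CC(=CCOC=C(C)C)c1cc(C)cc(OC)c1OC | intermediate
10 | 3-(2,3-dimethoxy-5-methylphenyl)-3-ethenyl-2,2-dimethylpent-4-enal (achiral) | O=CC(C)(C)C(C=C)(C=C)c1cc(C)cc(OC)c1OC | intermediate
11 | (3S)-3-(2,3-dimethoxy-5-methylphenyl)-3-ethenyl-2,2-dimethylcyclopentan-1-one | Cc1cc([C@@]2(C=C)CCC(=O)C2(C)C)c(OC)c(OC)c1 | intermediate
12 | (1S)-1-(2,3-dimethoxy-5-methylphenyl)-2,2-dimethyl-3-oxocyclopentane-1-carbaldehyde | Cc1cc([C@@]2(C=O)CCC(=O)C2(C)C)c(OC)c(OC)c1 | intermediate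
13 | bis-hydrazone of 12 (configuration at the quaternary carbon unchanged) | Cc1cc([C@@]2(C=NN)CCC(=NN)C2(C)C)c(OC)c(OC)c1 | intermediate
14 | 1,2-dimethoxy-5-methyl-3-[(1S)-1,2,2-trimethylcyclopentyl]benzene ((S)-herbertenediol dimethyl ether) | Cc1cc([C@@]2(C)CCCC2(C)C)c(OC)c(OC)c1 | intermediate
15 | 3,4-dimethoxy-5-[(1S)-1,2,2-trimethylcyclopentyl]benzaldehyde | O=Cc1cc(OC)c(OC)c([C@@]2(C)CCCC2(C)C)c1 | intermediate
16 | {3,4-dimethoxy-5-[(1S)-1,2,2-trimethylcyclopentyl]phenyl}methanol | OCc1cc(OC)c(OC)c([C@@]2(C)CCCC2(C)C)c1 | intermediate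
17 | 3-({3,4-dimethoxy-5-[(1S)-1,2,2-trimethylcyclopentyl]phenyl}methyl)-1,2-dimethoxy-4-methyl-6-[(1S)-1,2,2-trimethylcyclopentyl]benzene | Cc1cc([C@@]2(C)CCCC2(C)C)c(OC)c(OC)c1Cc1cc(OC)c(OC)c([C@@]2(C)CCCC2(C)C)c1 | intermediate
18 | 3-({3,4-dihydroxy-5-[(1S)-1,2,2-trimethylcyclopentyl]phenyl}methyl)-4-methyl-6-[(1S)-1,2,2-trimethylcyclopentyl]benzene-1,2-diol | Cc1cc([C@@]2(C)CCCC2(C)C)c(O)c(O)c1Cc1cc(O)c(O)c([C@@]2(C)CCCC2(C)C)c1 | target

**Step count and risks**

Total steps: 11. Longest linear sequence: 11 steps (1 → 18); 14 enters step 10 twice, once directly and once after steps 8 and 9.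

Steps most likely to fail:

1. Step 5. The catalyst may discriminate poorly between the two enantiotopic vinyl groups, or the hindered acyl-rhodium may decarbonylate and kill the catalyst.
Fallback (sets out from 1, comes back at 14): chirality transfer replaces catalyst control.
   - Lithiation of 1 as in step 1 (aryllithium 3) and addition to 4-methoxypent-3-en-2-one gives the carbinol 2-(2,3-dimethoxy-5-methylphenyl)-4-methoxypent-3-en-2-ol F1 (not isolated). Acidic work-up (Stork–Danheiser transposition, with equilibration) gives (3E)-4-(2,3-dimethoxy-5-methylphenyl)pent-3-en-2-one F2.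
   - Corey–Bakshi–Shibata reduction with the (S)-oxazaborolidine gives (2R,3E)-4-(2,3-dimethoxy-5-methylphenyl)pent-3-en-2-ol F3.
   - The conditions of step 4 with 8 give the ether 1-{(2E,4R)-4-[(2-methylprop-1-en-1-yl)oxy]pent-2-en-2-yl}-2,3-dimethoxy-5-methylbenzene F4 (not isolated). Its chair Claisen rearrangement, with the carbinol methyl equatorial, transfers the C–O stereocentre to the quaternary carbon and gives (3R,4E)-3-(2,3-dimethoxy-5-methylphenyl)-2,2,3-trimethylhex-4-enal F5.
   - Ethenolysis (second-generation Ru metathesis catalyst, ethylene) gives (3R)-3-(2,3-dimethoxy-5-methylphenyl)-2,2,3-trimethylpent-4-enal F6.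
   - Hydroacylation with achiral [Rh(dppe)]BF4 gives (3R)-3-(2,3-dimethoxy-5-methylphenyl)-2,2,3-trimethylcyclopentan-1-one F7, and Wolff–Kishner reduction as in step 7 gives 14.

2. Step 8. The electron-transfer oxidation may attack the ring instead (oxidative demethylation, nitration), or the benzylic cation may be captured by a second arene.
Fallback (sets out from 14, comes back at 18): radical bromination on a deactivated ring.
   - BBr3 converts 14 into 5-methyl-3-[(1S)-1,2,2-trimethylcyclopentyl]benzene-1,2-diol F8.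
   - Ac2O/pyridine gives 5-methyl-3-[(1S)-1,2,2-trimethylcyclopentyl]-1,2-phenylene diacetate F9, whose ring no longer competes for bromine.
   - NBS with AIBN in PhCF3 at 80 °C gives 5-(bromomethyl)-3-[(1S)-1,2,2-trimethylcyclopentyl]-1,2-phenylene diacetate F10.
   - Zn(OTf)2-promoted Friedel–Crafts benzylation of excess catechol F8 with F10 gives 5-({2,3-dihydroxy-6-methyl-4-[(1S)-1,2,2-trimethylcyclopentyl]phenyl}methyl)-3-[(1S)-1,2,2-trimethylcyclopentyl]-1,2-phenylene diacetate F11.
   - K2CO3 in MeOH under argon removes the acetates and gives 18.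

3. Step 10. The benzylic alcohol may alkylate itself or the product (oligomerisation), or attack the wrong ring position.
Fallback (sets out from 14, uses 15, comes back at 17): an aryllithium made from 14 adds to aldehyde 15, so that each partner can react in one role only and the ring position is set by the halogen.
   - NBS in MeCN at 0 °C brominates 14 at C6, between the C1 methoxy group and the methyl group, to give 1-bromo-2,3-dimethoxy-6-methyl-4-[(1S)-1,2,2-trimethylcyclopentyl]benzene F12.
   - Bromine–lithium exchange (n-BuLi, THF, −78 °C) gives {2,3-dimethoxy-6-methyl-4-[(1S)-1,2,2-trimethylcyclopentyl]phenyl}lithium F13 (not isolated).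
   - Addition to aldehyde 15 gives {2,3-dimethoxy-6-methyl-4-[(1S)-1,2,2-trimethylcyclopentyl]phenyl}{3,4-dimethoxy-5-[(1S)-1,2,2-trimethylcyclopentyl]phenyl}methanol F14 (mixture of carbinol epimers).
   - Ionic hydrogenation (Et3SiH, TFA, CH2Cl2) removes the hydroxyl group and gives 17.

**Further compounds**

F1 | step 5 | 2-(2,3-dimethoxy-5-methylphenyl)-4-methoxypent-3-en-2-ol | COC(C)=CC(C)(O)c1cc(C)cc(OC)c1OC
F2 | step 5 | (3E)-4-(2,3-dimethoxy-5-methylphenyl)pent-3-en-2-one | CC(=O)/C=C(\C)c1cc(C)cc(OC)c1OC
F3 | step 5 | (2R,3E)-4-(2,3-dimethoxy-5-methylphenyl)pent-3-en-2-ol | C[C@@H](O)/C=C(\C)c1cc(C)cc(OC)c1OC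
F4 | step 5 | 1-{(2E,4R)-4-[(2-methylprop-1-en-1-yl)oxy]pent-2-en-2-yl}-2,3-dimethoxy-5-methylbenzene | C[C@@H](OC=C(C)C)/C=C(\C)c1cc(C)cc(OC)c1OC
F5 | step 5 | (3R,4E)-3-(2,3-dimethoxy-5-methylphenyl)-2,2,3-trimethylhex-4-enal | Cc1cc([C@@](C(C)(C)C=O)(C)/C=C/C)c(OC)c(OC)c1
F6 | step 5 | (3R)-3-(2,3-dimethoxy-5-methylphenyl)-2,2,3-trimethylpent-4-enal | Cc1cc([C@@](C(C)(C)C=O)(C)C=C)c(OC)c(OC)c1
F7 | step 5 | (3R)-3-(2,3-dimethoxy-5-methylphenyl)-2,2,3-trimethylcyclopentan-1-one | Cc1cc([C@@]2(C)CCC(=O)C2(C)C)c(OC)c(OC)c1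
F8 | step 8 | 5-methyl-3-[(1S)-1,2,2-trimethylcyclopentyl]benzene-1,2-diol | Cc1cc([C@@]2(C)CCCC2(C)C)c(O)c(O)c1
F9 | step 8 | 5-methyl-3-[(1S)-1,2,2-trimethylcyclopentyl]-1,2-phenylene diacetate | Cc1cc([C@@]2(C)CCCC2(C)C)c(OC(C)=O)c(OC(C)=O)c1
F10 | step 8 | 5-(bromomethyl)-3-[(1S)-1,2,2-trimethylcyclopentyl]-1,2-phenylene diacetate | BrCc1cc(OC(C)=O)c(OC(C)=O)c([C@@]2(C)CCCC2(C)C)c1
F11 | step 8 | 5-({2,3-dihydroxy-6-methyl-4-[(1S)-1,2,2-trimethylcyclopentyl]phenyl}methyl)-3-[(1S)-1,2,2-trimethylcyclopentyl]-1,2-phenylene diacetate | Cc1cc([C@@]2(C)CCCC2(C)C)c(O)c(O)c1Cc1cc(OC(C)=O)c(OC(C)=O)c([C@@]2(C)CCCC2(C)C)c1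
F12 | step 10 | 1-bromo-2,3-dimethoxy-6-methyl-4-[(1S)-1,2,2-trimethylcyclopentyl]benzene | Cc1cc([C@@]2(C)CCCC2(C)C)c(OC)c(OC)c1Br
F13 | step 10 | {2,3-dimethoxy-6-methyl-4-[(1S)-1,2,2-trimethylcyclopentyl]phenyl}lithium | Cc1cc([C@@]2(C)CCCC2(C)C)c(OC)c(OC)c1[Li]
F14 | step 10 | {2,3-dimethoxy-6-methyl-4-[(1S)-1,2,2-trimethylcyclopentyl]phenyl}{3,4-dimethoxy-5-[(1S)-1,2,2-trimethylcyclopentyl]phenyl}methanol | Cc1cc([C@@]2(C)CCCC2(C)C)c(OC)c(OC)c1C(O)c1cc(OC)c(OC)c([C@@]2(C)CCCC2(C)C)c1
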